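**Retrosynthetic overview**
1. Feature: in ring A of the acacetin half (unprimed locants; apigenin half double-primed), O1 on C8a and the C4 carbonyl on C4a are ortho neighbours, and C5 next to C4a carries oxygen. This is the pattern left when a 3-alkoxyaryne C4a≡C8a takes up the C(=O)–O unit of a carboxylic acid.
2. Disconnections: (a) the five MOM ethers; (b) ring C of the acacetin half (C8a–O1, C4a–C4, O1–C2), giving an ortho-silylaryl triflate and 3-(4-methoxyphenyl)propiolic acid; (c) the C6–C8'' biaryl bond (Suzuki–Miyaura), giving 8''-iodo-tri-O-MOM-apigenin and a phloroglucinol-derived boronic acid.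
3. The SiMe3 group on C4a is installed on the phloroglucinol ring before the coupling (ortho-bromination, retro-Brook shift), with the C8a oxygen held as a benzyl ether. No organolithium reagent therefore meets a flavone carbonyl, and only hydrogenolysis and triflation follow the coupling.
4. Ring order: rings A'', B'' and C'' come intact with apigenin, ring A is phloroglucinol, and ring B comes with the propiolic acid. Ring C is the only ring built, in the penultimate step.

Key step: step 11

Assumption: the SMILES gives no descriptor for the C6–C8'' axis, so the biaryl is made as the racemate and no atroposelection is attempted.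

**Step 1**
Reactants: 1 apigenin
Product: 2 5,7-bis(methoxymethoxy)-2-[4-(methoxymethoxy)phenyl]-4H-chromen-4-one (tri-O-MOM-apigenin)
Conditions: NaH (4 equiv), MOMCl (4 equiv), DMF, 0 °C → rt
Reagents that add atoms: chloromethyl methyl ether (MOMCl), COCCl
Why: Williamson-type O-alkylation, in which NaH turns all three phenols, including the hydrogen-bonded C5''–OH, into phenoxides that the very reactive MOMCl alkylates on oxygen.

**Step 2**
Reactants: 2 tri-O-MOM-apigenin
Product: 3 8-iodo-5,7-bis(methoxymethoxy)-2-[4-(methoxymethoxy)phenyl]-4H-chromen-4-one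
Conditions: NIS (1.1 equiv), DMF, rt → 50 °C, dark
Reagents that add atoms: N-iodosuccinimide, O=C1CCC(=O)N1I
Why: Electrophilic aromatic iodination under neutral conditions that spare the acetals; the phloroglucinol-type ring A'' is far more nucleophilic than ring B'' or C3'', and C8'' (para to the C5'' ether) is the established site of attack once the C5'' hydroxyl is alkylated.

**Step 3**
Reactants: 4 phloroglucinol
Product: 5 3,5-bis(methoxymethoxy)phenol
Conditions: NaH (2.0 equiv), MOMCl (2.0 equiv), DMF, 0 °C → rt
Reagents that add atoms: chloromethyl methyl ether (MOMCl), COCCl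
Why: Williamson-type O-alkylation run with two equivalents of reagent; the distribution is statistical, so the bis-ether is separated by chromatography from the mono- and tris-ethers, which can be recycled.

**Step 4**
Reactants: 5 3,5-bis(methoxymethoxy)phenol
Product: 6 2-bromo-3,5-bis(methoxymethoxy)phenol
Conditions: NBS (1.0 equiv, slow addition), iPr2NH (10 mol %), CH2Cl2, −78 °C → 0 °C
Reagents that add atoms: N-bromosuccinimide, O=C1CCC(=O)N1Br
Why: Amine-catalysed ortho-selective electrophilic bromination of a phenol, in which the hydrogen-bonded N-bromoamine delivers bromine to one of the two equivalent positions next to OH, both less crowded than the position between the two MOM ethers.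

**Step 5**
Reactants: 6 2-bromo-3,5-bis(methoxymethoxy)phenol
Product: 8 3,5-bis(methoxymethoxy)-2-(trimethylsilyl)phenol, via aryl trimethylsilyl ether 7 (not isolated)
Conditions: HMDS, THF, 65 °C, then evaporation; n-BuLi (1.1 equiv), THF, −78 °C; aq NH4Cl
Reagents that add atoms: hexamethyldisilazane (HMDS), C[Si](C)(C)N[Si](C)(C)C
Why: O-silylation followed by bromine–lithium exchange sets off a retro-Brook (1,3 O-to-C) silyl shift, driven by the exchange of an aryllithium for a lithium phenoxide; this is the standard entry to ortho-silylphenols, and no carbonyl group is present here.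

**Step 6**
Reactants: 8 3,5-bis(methoxymethoxy)-2-(trimethylsilyl)phenol
Product: 9 [2-(benzyloxy)-4,6-bis(methoxymethoxy)phenyl]trimethylsilane
Conditions: BnBr, K2CO3, DMF, rt
Reagents that add atoms: benzyl bromide, BrCc1ccccc1
Why: Williamson ether synthesis on the only free phenol, giving a group that survives n-BuLi and aqueous base and is later removed without acid or fluoride.

**Step 7**
Reactants: 9 [2-(benzyloxy)-4,6-bis(methoxymethoxy)phenyl]trimethylsilane
Product: 11 [4-(benzyloxy)-2,6-bis(methoxymethoxy)-3-(trimethylsilyl)phenyl]boronic acid, via aryllithium 10 (not isolated)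
Conditions: n-BuLi (1.2 equiv), THF, 0 °C; B(OMe)3, −78 °C → rt; aq NH4Cl
Reagents that add atoms: trimethyl borate, COB(OC)OC; water, O
Why: Directed ortho-metalation and borylation, in which the C–H flanked by two chelating MOM ethers is removed in preference to the other C–H, which lies next to the weakly directing benzyl ether whose benzyl group is pushed over it by the neighbouring SiMe3.

**Step 8**
Reactants: 3 8-iodo-tri-O-MOM-apigenin; 11 arylboronic acid (1.5 equiv)
Product: 12 8-[4-(benzyloxy)-2,6-bis(methoxymethoxy)-3-(trimethylsilyl)phenyl]-5,7-bis(methoxymethoxy)-2-[4-(methoxymethoxy)phenyl]-4H-chromen-4-one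
Conditions: Pd(OAc)2 (5 mol %), SPhos (10 mol %), K3PO4 (3 equiv), toluene–H2O 10:1, 100 °C
Reagents that add atoms: none
Why: Suzuki–Miyaura coupling with a bulky, electron-rich dialkylbiarylphosphine, a ligand type established for tetra-ortho-substituted biaryls and 2,6-dialkoxyarylboronic acids; C8''–I is the only site for oxidative addition and the aryl–SiMe3 bond is inert without fluoride.

**Step 9**
Reactants: 12 biaryl benzyl ether
Product: 13 8-[4-hydroxy-2,6-bis(methoxymethoxy)-3-(trimethylsilyl)phenyl]-5,7-bis(methoxymethoxy)-2-[4-(methoxymethoxy)phenyl]-4H-chromen-4-one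
Conditions: H2 (1 atm), 10% Pd/C, EtOAc–MeOH, rt
Reagents that add atoms: none
Why: Catalytic hydrogenolysis of an aryl benzyl ether, which at atmospheric pressure under neutral conditions should leave the flavone C2''=C3'' bond, the MOM acetals and the aryl–silicon bond untouched.

**Step 10**
Reactants: 13 ortho-silylphenol
Product: 14 4-{5,7-bis(methoxymethoxy)-2-[4-(methoxymethoxy)phenyl]-4-oxo-4H-chromen-8-yl}-3,5-bis(methoxymethoxy)-2-(trimethylsilyl)phenyl trifluoromethanesulfonate
Conditions: PhNTf2 (1.3 equiv), DBU (1.5 equiv), MeCN, rt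
Reagents that add atoms: N-phenylbis(trifluoromethanesulfonimide), O=S(=O)(N(c1ccccc1)S(=O)(=O)C(F)(F)F)C(F)(F)F
Why: O-sulfonylation of the phenoxide with a mild triflyl donor routinely used on ortho-silylphenols, chosen over Tf2O so that neither the chromone carbonyl nor the acetals are activated.

**Step 11**
Reactants: 14 ortho-silylaryl triflate; 15 3-(4-methoxyphenyl)propiolic acid (1.2 equiv)
Product: 18 8-[5,7-bis(methoxymethoxy)-2-(4-methoxyphenyl)-4-oxo-4H-chromen-6-yl]-5,7-bis(methoxymethoxy)-2-[4-(methoxymethoxy)phenyl]-4H-chromen-4-one, via aryne 16 (not isolated), via ortho-hydroxyaryl ynone 17 (not isolated)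
Conditions: CsF (4 equiv), THF (0.02 M), 125 °C, sealed tube
Reagents that add atoms: none
Why: Fluoride attacks silicon and triflate leaves to give the 3-alkoxyaryne 16 (C4a≡C8a); the carboxylate oxygen of 15 bonds to C8a, the aryl anion left at C4a attacks the ester carbonyl through a four-membered alkoxide, and its opening (a net anionic Fries-type acyl shift) gives the phenoxide of ynone 17. The closest known reaction type is the intermolecular insertion of arynes into the C–O bond of carboxylic acids, which with arylpropiolic acids is known to deliver flavones in one pot. Ring C, the only ring closed, forms by 6-endo-dig oxa-Michael addition of the C8a phenoxide to the ynone β-carbon C2, the acid proton ending on C3, and the aprotic medium keeps the competing 5-exo-dig (aurone) closure reversible and unproductive. No stereocentre is created. The step needs regioselective addition to the unsymmetrical aryne, and the σ-withdrawing C5–OMOM group secures this by making C8a the more electrophilic terminus and placing the carbanion on C4a next to oxygen, while C8a (flanked by C8–H) is also the less hindered end. It further needs acyl transfer to outrun protonation of the C4a anion, which hot dilute THF, sparingly soluble CsF and only a slight excess of acid favour.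

**Step 12**
Reactants: 18 penta-O-MOM biflavone
Product: 19 8-[5,7-dihydroxy-2-(4-methoxyphenyl)-4-oxo-4H-chromen-6-yl]-5,7-dihydroxy-2-(4-hydroxyphenyl)-4H-chromen-4-one (target)
Conditions: HCl (1.25 M in MeOH), THF, 50 °C
Reagents that add atoms: none
Why: Acid-catalysed transacetalisation removes all five MOM ethers under conditions too mild to cleave the aryl methyl ether at C4' or to trigger a Wessely–Moser ring-opening isomerisation of the 6-linked half.

**Compound list**
1 | apigenin | O=c1cc(-c2ccc(O)cc2)oc2cc(O)cc(O)c12 | starting material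
2 | 5,7-bis(methoxymethoxy)-2-[4-(methoxymethoxy)phenyl]-4H-chromen-4-one | COCOc1ccc(-c2cc(=O)c3c(OCOC)cc(OCOC)cc3o2)cc1 | intermediate
3 | 8-iodo-5,7-bis(methoxymethoxy)-2-[4-(methoxymethoxy)phenyl]-4H-chromen-4-one | COCOc1ccc(-c2cc(=O)c3c(OCOC)cc(OCOC)c(I)c3o2)cc1 | intermediate
4 | phloroglucinol | Oc1cc(O)cc(O)c1 | starting material
5 | 3,5-bis(methoxymethoxy)phenol | COCOc1cc(O)cc(OCOC)c1 | intermediate
6 | 2-bromo-3,5-bis(methoxymethoxy)phenol | COCOc1cc(O)c(Br)c(OCOC)c1 | intermediate
7 | [2-bromo-3,5-bis(methoxymethoxy)phenoxy]trimethylsilane | COCOc1cc(O[Si](C)(C)C)c(Br)c(OCOC)c1 | intermediate (not isolated)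
8 | 3,5-bis(methoxymethoxy)-2-(trimethylsilyl)phenol | COCOc1cc(O)c([Si](C)(C)C)c(OCOC)c1 | intermediate
9 | [2-(benzyloxy)-4,6-bis(methoxymethoxy)phenyl]trimethylsilane | COCOc1cc(OCc2ccccc2)c([Si](C)(C)C)c(OCOC)c1 | intermediate
10 | [4-(benzyloxy)-2,6-bis(methoxymethoxy)-3-(trimethylsilyl)phenyl]lithium | COCOc1cc(OCc2ccccc2)c([Si](C)(C)C)c(OCOC)c1[Li] | intermediate (not isolated)
11 | [4-(benzyloxy)-2,6-bis(methoxymethoxy)-3-(trimethylsilyl)phenyl]boronic acid | COCOc1cc(OCc2ccccc2)c([Si](C)(C)C)c(OCOC)c1B(O)O | intermediate
12 | 8-[4-(benzyloxy)-2,6-bis(methoxymethoxy)-3-(trimethylsilyl)phenyl]-5,7-bis(methoxymethoxy)-2-[4-(methoxymethoxy)phenyl]-4H-chromen-4-one | COCOc1cc(OCc2ccccc2)c([Si](C)(C)C)c(OCOC)c1-c1c(OCOC)cc(OCOC)c2c(=O)cc(-c3ccc(OCOC)cc3)oc12 | intermediate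
13 | 8-[4-hydroxy-2,6-bis(methoxymethoxy)-3-(trimethylsilyl)phenyl]-5,7-bis(methoxymethoxy)-2-[4-(methoxymethoxy)phenyl]-4H-chromen-4-one | COCOc1cc(O)c([Si](C)(C)C)c(OCOC)c1-c1c(OCOC)cc(OCOC)c2c(=O)cc(-c3ccc(OCOC)cc3)oc12 | intermediate
14 | 4-{5,7-bis(methoxymethoxy)-2-[4-(methoxymethoxy)phenyl]-4-oxo-4H-chromen-8-yl}-3,5-bis(methoxymethoxy)-2-(trimethylsilyl)phenyl trifluoromethanesulfonate | COCOc1cc(OS(=O)(=O)C(F)(F)F)c([Si](C)(C)C)c(OCOC)c1-c1c(OCOC)cc(OCOC)c2c(=O)cc(-c3ccc(OCOC)cc3)oc12 | intermediate
15 | 3-(4-methoxyphenyl)propiolic acid | COc1ccc(C#CC(=O)O)cc1 | starting material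
16 | 8-[2,6-bis(methoxymethoxy)-3,4-didehydrophenyl]-5,7-bis(methoxymethoxy)-2-[4-(methoxymethoxy)phenyl]-4H-chromen-4-one (aryne C4a≡C8a) | COCOC1=CC#CC(OCOC)=C1c1c(OCOC)cc(OCOC)c2c(=O)cc(-c3ccc(OCOC)cc3)oc12 | intermediate (not isolated)
17 | 8-{4-hydroxy-2,6-bis(methoxymethoxy)-3-[3-(4-methoxyphenyl)prop-2-ynoyl]phenyl}-5,7-bis(methoxymethoxy)-2-[4-(methoxymethoxy)phenyl]-4H-chromen-4-one | COCOc1cc(O)c(C(=O)C#Cc2ccc(OC)cc2)c(OCOC)c1-c1c(OCOC)cc(OCOC)c2c(=O)cc(-c3ccc(OCOC)cc3)oc12 | intermediate (not isolated)
18 | 8-[5,7-bis(methoxymethoxy)-2-(4-methoxyphenyl)-4-oxo-4H-chromen-6-yl]-5,7-bis(methoxymethoxy)-2-[4-(methoxymethoxy)phenyl]-4H-chromen-4-one | COc1ccc(-c2cc(=O)c3c(OCOC)c(-c4c(OCOC)cc(OCOC)c5c(=O)cc(-c6ccc(OCOC)cc6)oc45)c(OCOC)cc3o2)cc1 | intermediate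
19 | 8-[5,7-dihydroxy-2-(4-methoxyphenyl)-4-oxo-4H-chromen-6-yl]-5,7-dihydroxy-2-(4-hydroxyphenyl)-4H-chromen-4-one | COc1ccc(-c2cc(=O)c3c(O)c(-c4c(O)cc(O)c5c(=O)cc(-c6ccc(O)cc6)oc45)c(O)cc3o2)cc1 | target

**Totals**
Total step count: 12.
Longest linear sequence: 10 steps (steps 3–12, from phloroglucinol).

**Steps most likely to fail**

Step 11. The C4a aryl anion may be protonated before the acyl shift, which stops the sequence at simple O-arylation of the acid. The propiolic acid may also decarboxylate at 125 °C, and the hindered substrate may lower conversion. The fallback sets out from 13 and uses the silicon only as a position marker. Ipso-iododesilylation with NIS in MeCN at 0 °C should give the ortho-iodophenol 8-[4-hydroxy-3-iodo-2,6-bis(methoxymethoxy)phenyl]-5,7-bis(methoxymethoxy)-2-[4-(methoxymethoxy)phenyl]-4H-chromen-4-one F1. A palladium-catalysed carbonylative Sonogashira coupling–cyclisation of this compound with commercial 4-ethynylanisole follows (PdCl2(dppf), CO, Et2NH, 120 °C). It builds C4a–C4 from CO and closes O1–C2 through the enaminone, and the route is rejoined at 18.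

Step 8. Protodeboronation of the 2,6-dialkoxyarylboronic acid in aqueous base may outrun the slow transmetalation and reductive elimination needed for a tetra-ortho-substituted biaryl, and 3 may suffer reductive loss of iodine. The fallback sets out from 9 and removes boron and water altogether. Lithiation as in step 7 gives 10, and ZnCl2 in THF converts it into [4-(benzyloxy)-2,6-bis(methoxymethoxy)-3-(trimethylsilyl)phenyl]zinc chloride F2. This is used directly in a Negishi coupling with 3 (Pd2(dba)3, RuPhos, THF, 70 °C), conditions that tolerate the flavone carbonyl, and the route is rejoined at 12.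

Step 4. Bromination may occur partly para to the hydroxyl (between the two MOM ethers) or twice, because the ring is very electron-rich. The fallback sets out from 5 and replaces electrophilic substitution by directed metalation. Carbamoylation (ClC(O)NEt2, NaH, THF) gives 3,5-bis(methoxymethoxy)phenyl diethylcarbamate F3. Treatment with s-BuLi/TMEDA in THF at −78 °C lithiates one of the two equivalent positions between the carbamate and a MOM ether, and TMSCl then gives 3,5-bis(methoxymethoxy)-2-(trimethylsilyl)phenyl diethylcarbamate F4. Reductive cleavage of the carbamate with LiAlH4 in THF releases the phenol, and the route is rejoined at 8.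

**Further compounds**
F1 | step 11 | 8-[4-hydroxy-3-iodo-2,6-bis(methoxymethoxy)phenyl]-5,7-bis(methoxymethoxy)-2-[4-(methoxymethoxy)phenyl]-4H-chromen-4-one | COCOc1cc(O)c(I)c(OCOC)c1-c1c(OCOC)cc(OCOC)c2c(=O)cc(-c3ccc(OCOC)cc3)oc12
F2 | step 8 | [4-(benzyloxy)-2,6-bis(methoxymethoxy)-3-(trimethylsilyl)phenyl]zinc chloride | COCOc1cc(OCc2ccccc2)c([Si](C)(C)C)c(OCOC)c1[Zn]Cl
F3 | step 4 | 3,5-bis(methoxymethoxy)phenyl diethylcarbamate | CCN(CC)C(=O)Oc1cc(OCOC)cc(OCOC)c1
F4 | step 4 | 3,5-bis(methoxymethoxy)-2-(trimethylsilyl)phenyl diethylcarbamate | CCN(CC)C(=O)Oc1cc(OCOC)cc(OCOC)c1[Si](C)(C)C
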